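**Strategy.** Everything rests on cutting ring A between O1 and C2. This shows that O1, C7a, C3a and C3 form a latent o-quinone methide, and that C2 is a one-carbon unit bearing only its aryl group, i.e. a benzylide carbon. The key step unites three pieces in one flask and forms three bonds and both stereocentres of ring A. The aryllithium of the finished ring B adds to a Boc-protected 5-cyanosalicylaldehyde; Boc transfer and loss of carbonate release the o-quinone methide; a chiral sulfonium 4-silyloxybenzylide adds at C3; the phenoxide O1 then displaces the sulfide at C2. The precursors are an aryl bromide, an aldehyde and a sulfonium salt. The same annulation first builds ring B.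

Key step: step 12

Abbreviation: TIPS = triisopropylsilyl. Atom labels: ring A = the formyl-bearing dihydrobenzofuran (O1, C2, C3); ring B = the second dihydrobenzofuran (O1', C2', C3', attached through C4').

The sulfide is used as the enantiomer whose benzylide bonds through the face that gives, after invertive ring closure, the (2R) centres; either enantiomer is available from the corresponding limonene.

Step 1
Reactants: 1 5-bromoresorcinol
Product: 2 2-bromo-4,6-dihydroxybenzaldehyde
Conditions: POCl3, DMF, MeCN, 0 °C → rt; then H2O, 50 °C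
Reagents that add atoms: N,N-dimethylformamide, CN(C)C=O; water, O
Why: Vilsmeier–Haack formylation should go para to one hydroxyl and ortho to the other (as with orcinol), the position between the two hydroxyls being less accessible to the chloroiminium ion.

Step 2
Reactants: 2 2-bromo-4,6-dihydroxybenzaldehyde
Product: 3 2-bromo-6-hydroxy-4-(triisopropylsilyloxy)benzaldehyde
Conditions: TIPSCl (1 equiv), imidazole, CH2Cl2, 0 °C
Reagents that add atoms: triisopropylsilyl chloride, CC(C)[Si](Cl)(C(C)C)C(C)C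
Why: Silyl ether formation should select the 4-hydroxyl, because the 6-hydroxyl is held in a hydrogen bond to the formyl group.

Step 3
Reactants: 3 2-bromo-6-hydroxy-4-(triisopropylsilyloxy)benzaldehyde
Product: 4 tert-butyl [3-bromo-2-formyl-5-(triisopropylsilyloxy)phenyl] carbonate
Conditions: Boc2O, DMAP (cat.), i-Pr2NEt, CH2Cl2, rt
Reagents that add atoms: di-tert-butyl dicarbonate, CC(C)(C)OC(=O)OC(=O)OC(C)(C)C
Why: DMAP-catalysed acyl transfer converts the chelated phenol into its aryl tert-butyl carbonate, the trigger group for the later o-quinone methide release.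

Step 4
Reactants: 1 5-bromoresorcinol
Product: 5 1-bromo-3,5-bis(triisopropylsilyloxy)benzene
Conditions: TIPSCl (2.2 equiv), imidazole, DMF, rt
Reagents that add atoms: triisopropylsilyl chloride, CC(C)[Si](Cl)(C(C)C)C(C)C
Why: Exhaustive silyl ether formation of both phenols gives a base-stable aryl bromide for halogen–lithium exchange.

Step 5
Reactants: 6 4-hydroxybenzaldehyde
Product: 7 4-(triisopropylsilyloxy)benzaldehyde
Conditions: TIPSCl, imidazole, DMF, rt
Reagents that add atoms: triisopropylsilyl chloride, CC(C)[Si](Cl)(C(C)C)C(C)C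
Why: Silyl ether formation of the single phenol is unproblematic.

Step 6
Reactants: 7 4-(triisopropylsilyloxy)benzaldehyde
Product: 8 [4-(triisopropylsilyloxy)phenyl]methanol
Conditions: NaBH4, MeOH, 0 °C
Reagents that add atoms: none
Why: Borohydride reduction of the aryl aldehyde leaves the aryl silyl ether untouched.

Step 7
Reactants: 8 [4-(triisopropylsilyloxy)phenyl]methanol
Product: 9 4-(triisopropylsilyloxy)benzyl bromide
Conditions: CBr4, PPh3, CH2Cl2, 0 °C
Reagents that add atoms: carbon tetrabromide, BrC(Br)(Br)Br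
Why: The Appel reaction brominates the benzylic alcohol under neutral conditions that spare the silyl ether.

Step 8
Reactants: 10 limonene of the appropriate hand
Product: 11 4,7,7-trimethyl-6-thiabicyclo[3.2.1]octane (isothiocineole)
Conditions: S8, γ-terpinene, neat, 110 °C
Reagents that add atoms: sulfur, S1SSSSSSS1
Why: Radical sulfuration of both alkenes with hydrogen transfer from γ-terpinene closes the thia bridge, and the limonene stereocentre (becoming C1) fixes C5 and C4 of the bicycle.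

Step 9
Reactants: 11 isothiocineole; 9 4-(triisopropylsilyloxy)benzyl bromide
Product: 12 6-[4-(triisopropylsilyloxy)benzyl]-4,7,7-trimethyl-6-thiabicyclo[3.2.1]octan-6-ium tetrafluoroborate (one diastereomer at sulfur from alkylation of the less hindered lone pair)
Conditions: NaBF4, CH2Cl2/H2O, rt
Reagents that add atoms: sodium tetrafluoroborate, [Na+].F[B-](F)(F)F
Why: S-Alkylation of the sulfide by the reactive benzylic bromide with counter-ion exchange gives the crystalline sulfonium salt.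

Step 10
Reactants: 5 1-bromo-3,5-bis(triisopropylsilyloxy)benzene; 4 tert-butyl [3-bromo-2-formyl-5-(triisopropylsilyloxy)phenyl] carbonate; 12 sulfonium tetrafluoroborate
Product: 15 ring B bromide (2R,3R)-4-bromo-3-[3,5-bis(triisopropylsilyloxy)phenyl]-6-(triisopropylsilyloxy)-2-[4-(triisopropylsilyloxy)phenyl]-2,3-dihydrobenzofuran, via aryllithium 13 (not isolated), via o-quinone methide 14 (not isolated)
Conditions: 5, t-BuLi (2 equiv), THF, −78 °C; add to 4, −78 °C; then the enantiomer of 12 that gives the (2R,3R) ring, LiN(SiMe3)2, −78 → 0 °C; chromatography removes any cis isomer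
Reagents that add atoms: none
Why: Proposed new method: 13 adds to the formyl group of 4, Boc shifts from the phenol to the new alkoxide and the phenoxide expels tert-butyl carbonate to give 14, which the benzylide of 12 attacks at its exocyclic carbon before the phenoxide displaces the sulfide (5-exo-tet, inversion); the closest known types are the [4+1] annulation of o-quinone methides with sulfonium ylides and the isothiocineole benzylide epoxidation of aldehydes, and the sulfide should fix C2' through its ylide face while the anti addition leading to the trans ring fixes C3' as R.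

Step 11
Reactants: 16 3-formyl-4-hydroxybenzonitrile
Product: 17 tert-butyl (4-cyano-2-formylphenyl) carbonate
Conditions: Boc2O, DMAP (cat.), i-Pr2NEt, THF, rt
Reagents that add atoms: di-tert-butyl dicarbonate, CC(C)(C)OC(=O)OC(=O)OC(C)(C)C
Why: DMAP-catalysed acyl transfer gives the aryl carbonate, and the nitrile serves as a formyl surrogate that is inert to ylides.

Step 12
Reactants: 15 ring B bromide; 17 tert-butyl (4-cyano-2-formylphenyl) carbonate; 12 sulfonium tetrafluoroborate
Product: 20 (2R,3R)-3-{(2R,3R)-3-[3,5-bis(triisopropylsilyloxy)phenyl]-6-(triisopropylsilyloxy)-2-[4-(triisopropylsilyloxy)phenyl]-2,3-dihydrobenzofuran-4-yl}-2-[4-(triisopropylsilyloxy)phenyl]-2,3-dihydrobenzofuran-5-carbonitrile, via aryllithium 18 (not isolated), via o-quinone methide 19 (not isolated)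
Conditions: 15, t-BuLi (2 equiv), THF, −78 °C; add to 17, −78 °C; then the enantiomer of 12 that gives the (2R,3R) ring, LiN(SiMe3)2, −78 → 0 °C; chromatography removes any cis isomer
Reagents that add atoms: none
Why: Proposed new method: aryllithium 18 adds to the formyl group of 17, the alkoxide takes the Boc group from the neighbouring phenol oxygen and the freed phenoxide expels tert-butyl carbonate to give o-quinone methide 19, whose exocyclic carbon (future C3) is attacked by the benzylide of 12, after which the phenoxide O1 of the betaine displaces the sulfide at C2. The closest known reaction types are the anionic Boc-transfer generation of o-quinone methides from O-Boc salicylaldehydes, the [4+1] annulation of o-quinone methides with sulfonium ylides and the isothiocineole benzylide epoxidation of aldehydes; new is their combination with a chiral semi-stabilised benzylide. Ring A closes by 5-exo-tet O-alkylation, an SN2 displacement with inversion at C2. C2 is controlled by the sulfide (one ylide face bonds to C3, then inversion), and C3 by the anti mode of conjugate addition that leads to the trans ring, so with the chosen sulfide enantiomer the trans isomer should be (2R,3R) by reagent control, while a cis isomer, which would differ at C3, is separated. The step needs 1,4- rather than 1,2-attack on 19 (secured by rearomatisation), attack of 18 on the aldehyde rather than the nitrile or carbonate (secured at −78 °C), and base-free, cold conditions that leave the ring B stereocentres untouched.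

Step 13
Reactants: 20 protected nitrile
Product: 21 (2R,3R)-3-{(2R,3R)-3-[3,5-bis(triisopropylsilyloxy)phenyl]-6-(triisopropylsilyloxy)-2-[4-(triisopropylsilyloxy)phenyl]-2,3-dihydrobenzofuran-4-yl}-2-[4-(triisopropylsilyloxy)phenyl]-2,3-dihydrobenzofuran-5-carbaldehyde
Conditions: i-Bu2AlH, CH2Cl2, −78 °C; aq. Rochelle salt, then wet silica
Reagents that add atoms: water, O
Why: Partial reduction of the aryl nitrile stops at the aluminium aldimine, which hydrolyses to the aldehyde, while silyl and aryl ethers are inert.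

Step 14
Reactants: 21 pentakis-TIPS ether of the target
Product: 22 (2R,3R)-3-[(2R,3R)-3-(3,5-dihydroxyphenyl)-6-hydroxy-2-(4-hydroxyphenyl)-2,3-dihydrobenzofuran-4-yl]-2-(4-hydroxyphenyl)-2,3-dihydrobenzofuran-5-carbaldehyde (target)
Conditions: Bu4NF, AcOH (1:1), THF, 0 °C
Reagents that add atoms: none
Why: Acetic-acid-buffered fluoride cleaves the five aryl silyl ethers near neutral pH, which should avoid both acid ionisation and base-induced opening of the dihydrobenzofurans.

**Compound list**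

1 | 5-bromoresorcinol | Oc1cc(O)cc(Br)c1 | starting material
2 | 2-bromo-4,6-dihydroxybenzaldehyde | O=Cc1c(O)cc(O)cc1Br | intermediate
3 | 2-bromo-6-hydroxy-4-(triisopropylsilyloxy)benzaldehyde | O=Cc1c(O)cc(O[Si](C(C)C)(C(C)C)C(C)C)cc1Br | intermediate
4 | tert-butyl [3-bromo-2-formyl-5-(triisopropylsilyloxy)phenyl] carbonate | O=Cc1c(OC(=O)OC(C)(C)C)cc(O[Si](C(C)C)(C(C)C)C(C)C)cc1Br | intermediate
5 | 1-bromo-3,5-bis(triisopropylsilyloxy)benzene | Brc1cc(O[Si](C(C)C)(C(C)C)C(C)C)cc(O[Si](C(C)C)(C(C)C)C(C)C)c1 | intermediate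
6 | 4-hydroxybenzaldehyde | O=Cc1ccc(O)cc1 | starting material
7 | 4-(triisopropylsilyloxy)benzaldehyde | O=Cc1ccc(O[Si](C(C)C)(C(C)C)C(C)C)cc1 | intermediate
8 | [4-(triisopropylsilyloxy)phenyl]methanol | OCc1ccc(O[Si](C(C)C)(C(C)C)C(C)C)cc1 | intermediate
9 | 4-(triisopropylsilyloxy)benzyl bromide | BrCc1ccc(O[Si](C(C)C)(C(C)C)C(C)C)cc1 | intermediate
10 | limonene (one enantiomer; the structures do not show the hand of 10, 11 or 12) | CC1=CCC(CC1)C(C)=C | starting material
11 | 4,7,7-trimethyl-6-thiabicyclo[3.2.1]octane (isothiocineole) | CC1CCC2CC1SC2(C)C | intermediate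
12 | 6-[4-(triisopropylsilyloxy)benzyl]-4,7,7-trimethyl-6-thiabicyclo[3.2.1]octan-6-ium tetrafluoroborate | CC1CCC2CC1[S+](Cc1ccc(O[Si](C(C)C)(C(C)C)C(C)C)cc1)C2(C)C.F[B-](F)(F)F | intermediate
13 | [3,5-bis(triisopropylsilyloxy)phenyl]lithium | [Li]c1cc(O[Si](C(C)C)(C(C)C)C(C)C)cc(O[Si](C(C)C)(C(C)C)C(C)C)c1 | intermediate
14 | 6-[3,5-bis(triisopropylsilyloxy)benzylidene]-5-bromo-3-(triisopropylsilyloxy)cyclohexa-2,4-dien-1-one (alkene geometry open) | O=C1C=C(O[Si](C(C)C)(C(C)C)C(C)C)C=C(Br)C1=Cc1cc(O[Si](C(C)C)(C(C)C)C(C)C)cc(O[Si](C(C)C)(C(C)C)C(C)C)c1 | intermediate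
15 | (2R,3R)-4-bromo-3-[3,5-bis(triisopropylsilyloxy)phenyl]-6-(triisopropylsilyloxy)-2-[4-(triisopropylsilyloxy)phenyl]-2,3-dihydrobenzofuran | Brc1cc(O[Si](C(C)C)(C(C)C)C(C)C)cc2c1[C@@H](c1cc(O[Si](C(C)C)(C(C)C)C(C)C)cc(O[Si](C(C)C)(C(C)C)C(C)C)c1)[C@H](c1ccc(O[Si](C(C)C)(C(C)C)C(C)C)cc1)O2 | intermediate
16 | 3-formyl-4-hydroxybenzonitrile | N#Cc1ccc(O)c(C=O)c1 | starting material
17 | tert-butyl (4-cyano-2-formylphenyl) carbonate | N#Cc1ccc(OC(=O)OC(C)(C)C)c(C=O)c1 | intermediate
18 | {(2R,3R)-3-[3,5-bis(triisopropylsilyloxy)phenyl]-6-(triisopropylsilyloxy)-2-[4-(triisopropylsilyloxy)phenyl]-2,3-dihydrobenzofuran-4-yl}lithium | [Li]c1cc(O[Si](C(C)C)(C(C)C)C(C)C)cc2c1[C@@H](c1cc(O[Si](C(C)C)(C(C)C)C(C)C)cc(O[Si](C(C)C)(C(C)C)C(C)C)c1)[C@H](c1ccc(O[Si](C(C)C)(C(C)C)C(C)C)cc1)O2 | intermediate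
19 | 3-{[(2R,3R)-ring B-4-yl]methylidene}-4-oxocyclohexa-1,5-diene-1-carbonitrile, ring B silylated as in 15 (alkene geometry open) | N#CC1=CC(=Cc2cc(O[Si](C(C)C)(C(C)C)C(C)C)cc3c2[C@@H](c2cc(O[Si](C(C)C)(C(C)C)C(C)C)cc(O[Si](C(C)C)(C(C)C)C(C)C)c2)[C@H](c2ccc(O[Si](C(C)C)(C(C)C)C(C)C)cc2)O3)C(=O)C=C1 | intermediate
20 | (2R,3R)-3-{(2R,3R)-3-[3,5-bis(triisopropylsilyloxy)phenyl]-6-(triisopropylsilyloxy)-2-[4-(triisopropylsilyloxy)phenyl]-2,3-dihydrobenzofuran-4-yl}-2-[4-(triisopropylsilyloxy)phenyl]-2,3-dihydrobenzofuran-5-carbonitrile | N#Cc1ccc2c(c1)[C@@H](c1cc(O[Si](C(C)C)(C(C)C)C(C)C)cc3c1[C@@H](c1cc(O[Si](C(C)C)(C(C)C)C(C)C)cc(O[Si](C(C)C)(C(C)C)C(C)C)c1)[C@H](c1ccc(O[Si](C(C)C)(C(C)C)C(C)C)cc1)O3)[C@H](c1ccc(O[Si](C(C)C)(C(C)C)C(C)C)cc1)O2 | intermediate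
21 | the corresponding 5-carbaldehyde (pentakis-TIPS ether of the target) | O=Cc1ccc2c(c1)[C@@H](c1cc(O[Si](C(C)C)(C(C)C)C(C)C)cc3c1[C@@H](c1cc(O[Si](C(C)C)(C(C)C)C(C)C)cc(O[Si](C(C)C)(C(C)C)C(C)C)c1)[C@H](c1ccc(O[Si](C(C)C)(C(C)C)C(C)C)cc1)O3)[C@H](c1ccc(O[Si](C(C)C)(C(C)C)C(C)C)cc1)O2 | intermediate
22 | (2R,3R)-3-[(2R,3R)-3-(3,5-dihydroxyphenyl)-6-hydroxy-2-(4-hydroxyphenyl)-2,3-dihydrobenzofuran-4-yl]-2-(4-hydroxyphenyl)-2,3-dihydrobenzofuran-5-carbaldehyde | O=Cc1ccc2c(c1)[C@@H](c1cc(O)cc3c1[C@@H](c1cc(O)cc(O)c1)[C@H](c1ccc(O)cc1)O3)[C@H](c1ccc(O)cc1)O2 | target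

**Step count.** Total: 14 steps. Longest linear sequence: 8 steps (steps 5, 6, 7, 9, 10, 12, 13, 14).

**Steps most likely to fail**

Step 12 (key step, proposed new method). The benzylide may decompose by sigmatropic rearrangement before the o-quinone methide is released, the hindered aryllithium may attack the carbonate instead of the aldehyde, or the topicity of the conjugate addition may favour the cis ring. The fallback uses known chemistry, sets out from 15 and comes back at 20, and still closes ring A at O1–C2, now through the acid-generated p-silyloxybenzyl cation at C2. Phenol 16 is protected (MOMCl, i-Pr2NEt) as 3-formyl-4-(methoxymethoxy)benzonitrile F7. Aryllithium 18 adds to it to give the diarylmethanol F8, which DMP oxidises to the diaryl ketone F9. Corey–Chaykovsky methylenation (Me3S+ I−, KN(SiMe3)2) gives the 1,1-diaryloxirane F10, and ZnI2 rearranges it (Meinwald) to the diarylacetaldehyde F11. 4-(Triisopropylsilyloxy)phenylmagnesium bromide F12, made from commercial (4-bromophenoxy)triisopropylsilane and Mg, adds to give the 1,1,2-triarylethanol F13. p-TsOH in MeOH/CH2Cl2 then removes the MOM group and ionises the carbinol, and the phenol closes ring A trans to give 20. C3 is only substrate-controlled on this path, so its epimer is removed by chromatography.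

Step 10 (proposed new method). Face control by the sulfide may be insufficient on the o-quinone methide flanked by bromine, or the ylide may be lost before the methide forms. The fallback uses known chemistry, sets out from 3 and comes back at 15; it closes ring B through C2'–C3' by enantioselective C–H insertion of a donor/donor rhodium carbene. Phenol 3 is alkylated with bromide 9 (K2CO3, acetone) to the benzyl ether aldehyde F1. Aryllithium 13 adds to give the carbinol F2, which DMP oxidises to the benzophenone F3. Hydrazine (EtOH, AcOH cat., reflux) gives the hydrazone F4, and MnO2 oxidises it to the diazo compound F5. Rh2(R-PTAD)4 (or its enantiomer, whichever gives the 3R series) inserts the carbene into the benzylic O–CH2 bond to give the cis-(2S,3R)-dihydrobenzofuran F6. CF3CO2H in CH2Cl2 then epimerises C2' through the benzylic cation to the trans isomer 15.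

Step 14. Fluoride may trigger retro-oxa-Michael opening of ring A: the 4-oxidophenyl group at C2 can expel the formyl-stabilised phenoxide O1, and tautomerisation of the resulting quinone methide would scramble C3. The fallback sets out from 21 and comes back at 22; it removes the leaving-group activation before desilylation. NaBH4 reduces the formyl group to the silylated benzylic alcohol F14. Bu4NF/AcOH then gives the pentaphenol benzylic alcohol F15, and activated MnO2 in acetone re-oxidises the benzylic alcohol selectively to 22.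

**Further compounds**

F1 | step 10 | 2-bromo-6-[4-(triisopropylsilyloxy)benzyloxy]-4-(triisopropylsilyloxy)benzaldehyde | O=Cc1c(OCc2ccc(O[Si](C(C)C)(C(C)C)C(C)C)cc2)cc(O[Si](C(C)C)(C(C)C)C(C)C)cc1Br
F2 | step 10 | [3,5-bis(triisopropylsilyloxy)phenyl]{2-bromo-6-[4-(triisopropylsilyloxy)benzyloxy]-4-(triisopropylsilyloxy)phenyl}methanol (racemic) | OC(c1cc(O[Si](C(C)C)(C(C)C)C(C)C)cc(O[Si](C(C)C)(C(C)C)C(C)C)c1)c1c(OCc2ccc(O[Si](C(C)C)(C(C)C)C(C)C)cc2)cc(O[Si](C(C)C)(C(C)C)C(C)C)cc1Br
F3 | step 10 | the corresponding benzophenone | O=C(c1cc(O[Si](C(C)C)(C(C)C)C(C)C)cc(O[Si](C(C)C)(C(C)C)C(C)C)c1)c1c(OCc2ccc(O[Si](C(C)C)(C(C)C)C(C)C)cc2)cc(O[Si](C(C)C)(C(C)C)C(C)C)cc1Br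
F4 | step 10 | the corresponding hydrazone | NN=C(c1cc(O[Si](C(C)C)(C(C)C)C(C)C)cc(O[Si](C(C)C)(C(C)C)C(C)C)c1)c1c(OCc2ccc(O[Si](C(C)C)(C(C)C)C(C)C)cc2)cc(O[Si](C(C)C)(C(C)C)C(C)C)cc1Br
F5 | step 10 | the corresponding diaryldiazomethane | [N-]=[N+]=C(c1cc(O[Si](C(C)C)(C(C)C)C(C)C)cc(O[Si](C(C)C)(C(C)C)C(C)C)c1)c1c(OCc2ccc(O[Si](C(C)C)(C(C)C)C(C)C)cc2)cc(O[Si](C(C)C)(C(C)C)C(C)C)cc1Br
F6 | step 10 | (2S,3R)-4-bromo-3-[3,5-bis(triisopropylsilyloxy)phenyl]-6-(triisopropylsilyloxy)-2-[4-(triisopropylsilyloxy)phenyl]-2,3-dihydrobenzofuran (cis) | Brc1cc(O[Si](C(C)C)(C(C)C)C(C)C)cc2c1[C@@H](c1cc(O[Si](C(C)C)(C(C)C)C(C)C)cc(O[Si](C(C)C)(C(C)C)C(C)C)c1)[C@@H](c1ccc(O[Si](C(C)C)(C(C)C)C(C)C)cc1)O2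
F7 | step 12 | 3-formyl-4-(methoxymethoxy)benzonitrile | N#Cc1ccc(OCOC)c(C=O)c1
F8 | step 12 | [5-cyano-2-(methoxymethoxy)phenyl](ring B-4-yl)methanol, ring B silylated as in 15, carbinol centre as a mixture | N#Cc1ccc(OCOC)c(c1)C(O)c1cc(O[Si](C(C)C)(C(C)C)C(C)C)cc2c1[C@@H](c1cc(O[Si](C(C)C)(C(C)C)C(C)C)cc(O[Si](C(C)C)(C(C)C)C(C)C)c1)[C@H](c1ccc(O[Si](C(C)C)(C(C)C)C(C)C)cc1)O2
F9 | step 12 | the corresponding diaryl ketone | N#Cc1ccc(OCOC)c(c1)C(=O)c1cc(O[Si](C(C)C)(C(C)C)C(C)C)cc2c1[C@@H](c1cc(O[Si](C(C)C)(C(C)C)C(C)C)cc(O[Si](C(C)C)(C(C)C)C(C)C)c1)[C@H](c1ccc(O[Si](C(C)C)(C(C)C)C(C)C)cc1)O2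
F10 | step 12 | the corresponding 2,2-diaryloxirane, new centre as a mixture | N#Cc1ccc(OCOC)c(c1)C1(CO1)c1cc(O[Si](C(C)C)(C(C)C)C(C)C)cc2c1[C@@H](c1cc(O[Si](C(C)C)(C(C)C)C(C)C)cc(O[Si](C(C)C)(C(C)C)C(C)C)c1)[C@H](c1ccc(O[Si](C(C)C)(C(C)C)C(C)C)cc1)O2
F11 | step 12 | 2-[5-cyano-2-(methoxymethoxy)phenyl]-2-(ring B-4-yl)acetaldehyde, C3 as a mixture | N#Cc1ccc(OCOC)c(c1)C(C=O)c1cc(O[Si](C(C)C)(C(C)C)C(C)C)cc2c1[C@@H](c1cc(O[Si](C(C)C)(C(C)C)C(C)C)cc(O[Si](C(C)C)(C(C)C)C(C)C)c1)[C@H](c1ccc(O[Si](C(C)C)(C(C)C)C(C)C)cc1)O2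
F12 | step 12 | 4-(triisopropylsilyloxy)phenylmagnesium bromide | Br[Mg]c1ccc(O[Si](C(C)C)(C(C)C)C(C)C)cc1
F13 | step 12 | 2-[5-cyano-2-(methoxymethoxy)phenyl]-2-(ring B-4-yl)-1-[4-(triisopropylsilyloxy)phenyl]ethanol, new centres as a mixture | N#Cc1ccc(OCOC)c(c1)C(C(O)c1ccc(O[Si](C(C)C)(C(C)C)C(C)C)cc1)c1cc(O[Si](C(C)C)(C(C)C)C(C)C)cc2c1[C@@H](c1cc(O[Si](C(C)C)(C(C)C)C(C)C)cc(O[Si](C(C)C)(C(C)C)C(C)C)c1)[C@H](c1ccc(O[Si](C(C)C)(C(C)C)C(C)C)cc1)O2
F14 | step 14 | 5-(hydroxymethyl) analogue of 21 (pentakis-TIPS ether) | OCc1ccc2c(c1)[C@@H](c1cc(O[Si](C(C)C)(C(C)C)C(C)C)cc3c1[C@@H](c1cc(O[Si](C(C)C)(C(C)C)C(C)C)cc(O[Si](C(C)C)(C(C)C)C(C)C)c1)[C@H](c1ccc(O[Si](C(C)C)(C(C)C)C(C)C)cc1)O3)[C@H](c1ccc(O[Si](C(C)C)(C(C)C)C(C)C)cc1)O2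
F15 | step 14 | 5-(hydroxymethyl) analogue of the target (pentaphenol) | OCc1ccc2c(c1)[C@@H](c1cc(O)cc3c1[C@@H](c1cc(O)cc(O)c1)[C@H](c1ccc(O)cc1)O3)[C@H](c1ccc(O)cc1)O2
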